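## Structural features

The target is a stilbenoid trimer made of two 2,3-diaryl-2,3-dihydrobenzofurans: unit 1 (O1, C2, C3 fused to benzo ring B) and unit 2 (O1', C2', C3' fused to benzo ring B'), joined by the single bond C3–C6', so that ring B' is both the benzo ring of unit 2 and the aryl group on C3 of unit 1. Unit 1 carries a 4-hydroxyphenyl group on C2, a hydroxyl on C4 and an (E)-4-hydroxystyryl group on C6; unit 2 carries a 2,4-dihydroxyphenyl group (ring A') on C2', a 3,5-dihydroxyphenyl group on C3' and a hydroxyl on C4'. There are four stereocentres in two adjacent pairs, C2/C3 and C2'/C3', all R and both pairs trans; ring B' insulates the pairs from each other, so each pair needs its own reagent control. The fragile elements are the eight free phenols, the (E)-stilbene and the two benzylic ether bonds C2–O1 and C2'–O1'; the second is flanked by the ortho and para oxygens of ring A' and ionises most easily. Because trans is the more stable arrangement, C3 and C3' hold the configuration, and C2 and C2' can recover from a reversible ring opening. The real difficulty is twofold: in both benzo rings the fusion carbon (C3a, C3a') lies between two oxygenated carbons, so the heterocycle is hard to build on a resorcinol, and the two units meet at a stereogenic, doubly benzylic carbon (C3). The key step exploits the fact that O1' is bonded to C7a', which in an open-chain precursor is the only unsubstituted ortho carbon of a 4-bromo-2-methoxyphenyl ring, so the C2' hydroxyl can steer palladium to that C–H bond and close O1'–C7a'; O1–C7a of unit 1 has the same relationship.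

## Logic of the disconnections

**25 from 24.** The eight O–CH3 bonds are cut. Methyl is the only phenol protection that has no insertable C–H for the carbene steps and survives oxidant, organozinc and palladium. The demand on the forward step is ether cleavage without loss of the benzylic C–O bonds or the alkene; the trans rings are the thermodynamic ones, so reversible opening at C2 or C2' is tolerable as long as C3 and C3' stay untouched.

**24 from 22 and 23.** The C6–C(vinyl) bond is cut. The alkene is the group least compatible with radical and organometallic steps, so it comes last; the bromide on C6 is already present from the building block. The forward Heck reaction must give the linear E alkene.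

**22 from 19 and 13.** The C3–C6' bond is cut, which splits the skeleton into two halves of equal size made by the same chemistry. Forward, a C3 radical from the acid 19 must accept the aryl group of 13 on the face away from the C2 aryl group, and the aryl bromide of 19 must remain a spectator.

**13 from 9 and 10.** The C3'–aryl bond is cut in the same way. This reduces unit 2 to a carboxylic acid whose only lasting stereocentre is C2', and it rehearses the union step with a cheap aryl partner. The demand is trans delivery and tolerance of the C6'–Br bond.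

**9 from 8, and 19 from 18.** Only the ester O–CH3 bond is cut. The forward hydrolysis must avoid enolisation followed by β-elimination of the ring oxygen, which would erase C2' (or C2); a neutral tin hydroxide reagent is therefore chosen over aqueous base.

**8 from 7, and 18 from 17 (key disconnection).** The O1'–C7a' bond (O1–C7a in unit 1) is cut. The benzo ring then starts as a simple mono-oxygenated bromoarene, and the crowded position between two oxygens never has to be functionalised. Compound 7 is specified as the single syn (2R,3R) isomer: this is the isomer that closes directly to the 2',3'-trans ester, so no basic equilibration at C3' is needed. The forward step needs a hydroxyl-directed C–H oxygenation that spares the secondary alcohol, the electron-rich ring A' and the C–Br bond.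

**7 from 3 and 5 by way of 6; 17 from 3 and 15 by way of 16.** The C2'–C3' bond (C2–C3) is cut between the ester-bearing carbon and the carbinol carbon. One diazo ester, 3, serves both units, and the oxygen needed for the ring closure comes in with the benzyl ether. The forward carbene C–H insertion must be syn-selective and enantioselective at the carbinol carbon, which becomes C2' (C2).

**3 from 1 by way of 2; 5 from 4; 15 from 14.** Only C–N2, ester C–O and O–Si bonds are cut; these are functional-group operations on purchasable compounds.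

## Other disconnections considered

**Alternative 1:** The cut removes both aryl groups of unit 2 at once, the C2'–ring A' bond and the C3'–aryl bond, across the C2'=C3' bond of benzofuran A1. Forward, A1 is lithiated at C2' and combined with boronic ester A2 to give a boronate; a chiral arylpalladium species from triflate A3 attacks C3', ring A' shifts from boron to C2' anti to palladium, and reductive elimination gives A4, which is then protodeboronated with retention.
- In its favour: two C–C bonds and both stereocentres of unit 2 arise in one stereospecific event, and the trans relation is enforced by the anti 1,2-shift. On step economy for unit 2 and on the mechanistic coupling of the two centres it is better than the chosen plan, which relays C2' to C3' through a radical.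
- Against it here: A1 already contains the O1'–C7a' bond, so the hard oxygenation pattern is moved into a starting material and not solved. Ring A' is an ortho-substituted migrating group. A4 is a tertiary benzylic boronate with the ring oxygen on the same carbon, so activation at boron can trigger ring opening in place of protodeboronation.
- Comparison: the halide handle for unit 1 is equal in both plans. The chosen plan sets C2' by a reaction type known on exactly this substrate class and uses one diazo ester for both units.

**Alternative 2:** The cut is through ring B' itself, at C5'–C6' and C3a'–C4'. Forward, malonate A6 adds to the enone A5 carried on C3 of unit 1, and the methyl ketone enolate closes onto a malonate ester under alkoxide to give the cyclohexanedione A7, which must then be decarboxylated and aromatised.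
- In its favour: the inter-unit bond C3–C6' is never made by cross-coupling, because it is already the C3–Cβ bond of A5. On this point it is better than the chosen plan, whose union step spends an excess of a precious zinc reagent. The chemistry is cheap and ionic.
- Against it here: C3–H of A5 is γ to the enone, so alkoxide can move the double bond or epimerise C3. After aromatisation C3a' is a CH between two oxygens, the position the chosen plan avoids, and it must still be functionalised to grow the second heterocycle. Unit 2 then needs a separate asymmetric method, with unit 1 as a chiral bystander.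
- Comparison: unit 1 can be made equally well in either plan. In step count and in control of C2'/C3' the chosen plan is better.

**Alternative 3:** The cut is at C2–C3 and C2'–C3'. Forward, the bis-hydrazone A8 is oxidised in the flask to two diaryl diazo groups, and a chiral dirhodium tetracarboxylate effects two 1,5 C–H insertions into the O–CH2–aryl groups to give the cis,cis compound A9, followed by epimerisation at C2 and C2'.
- In its favour: both C3–aryl bonds exist before ring closure, so no decarboxylative arylation and no fragment union by organozinc is needed, and the aryl–O bonds come from simple O-benzylation. It is better in step economy after the precursor. It is equal in its reliance on a chiral dirhodium carboxylate, and donor/donor carbenes are at least as chemoselective as the donor/acceptor carbene used here.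
- Against it here: A8 requires two diaryl ketones flanked by two ortho oxygens, whose assembly and hydrazone formation are hindered. The second insertion runs under double stereodifferentiation. A9 has the wrong relative configuration at both rings, so two benzylic epimerisations through ring-opened cations are needed, and C2 is much less ready to ionise than C2'.
- Comparison: the chosen plan delivers trans directly at each ring and keeps the two units independent until late.

Key step: step 6

Assumption: Rh2(S-PTAD)4 (dirhodium tetrakis[(S)-N-phthaloyl-1-adamantylglycinate]) is taken to be the catalyst enantiomer that gives the (3R) silyl ethers 6 and 16; if the sense of induction proves opposite, Rh2(R-PTAD)4 is used in steps 4 and 10 with no other change.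

Assumption: in steps 8 and 14 one aryl group of the diarylzinc reagent is transferred.

## Route

Step 1
Reactants: 1 2-(4-bromo-2-methoxyphenyl)acetic acid
Product: 2 methyl 2-(4-bromo-2-methoxyphenyl)acetate
Conditions: MeOH, H2SO4 (cat.), reflux
Reagents that add atoms: methanol, CO
Why: Fischer esterification of an unhindered arylacetic acid; the aryl bromide and methyl ether are inert to acid catalysis.

Step 2
Reactants: 2 methyl 2-(4-bromo-2-methoxyphenyl)acetate
Product: 3 methyl 2-(4-bromo-2-methoxyphenyl)-2-diazoacetate
Conditions: p-ABSA, DBU, MeCN, 0 °C to rt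
Reagents that add atoms: 4-acetamidobenzenesulfonyl azide (p-ABSA), CC(=O)Nc1ccc(cc1)S(=O)(=O)N=[N+]=[N-]
Why: Regitz diazo transfer; DBU forms the ester enolate of the benzylic CH2, which attacks the terminal nitrogen of the sulfonyl azide and expels the sulfonamide to give the donor/acceptor diazo ester.

Step 3
Reactants: 4 (2,4-dimethoxyphenyl)methanol
Product: 5 tert-butyl[(2,4-dimethoxyphenyl)methoxy]dimethylsilane
Conditions: TBSCl, imidazole, CH2Cl2, rt
Reagents that add atoms: tert-butyldimethylsilyl chloride, CC(C)(C)[Si](C)(C)Cl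
Why: Silylation of a primary alcohol; the silyl ether removes the O–H bond that a carbene would attack and makes the benzylic C–H bonds good hydride donors for the next step.

Step 4
Reactants: 3 methyl 2-(4-bromo-2-methoxyphenyl)-2-diazoacetate; 5 tert-butyl[(2,4-dimethoxyphenyl)methoxy]dimethylsilane
Product: 6 methyl (2R,3R)-2-(4-bromo-2-methoxyphenyl)-3-[(tert-butyldimethylsilyl)oxy]-3-(2,4-dimethoxyphenyl)propanoate
Conditions: Rh2(S-PTAD)4 (1 mol%), 5 (2 equiv), 2,2-dimethylbutane, 50 °C, slow addition of 3
Reagents that add atoms: none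
Why: Intermolecular rhodium carbene C–H insertion into the benzylic C–H bond next to the silyloxy group, through a concerted three-centre transition state with hydride-transfer character that the oxygen and the electron-rich ring stabilise. The chiral carboxylate pocket selects one enantiotopic C–H bond and so sets C3 as R, and the preferred approach of the substrate to the carbene gives the syn (2R) relation. Excess 5 and slow addition of 3 suppress carbene dimerisation and insertion into the ortho methoxy group.

Step 5
Reactants: 6 methyl (2R,3R)-2-(4-bromo-2-methoxyphenyl)-3-[(tert-butyldimethylsilyl)oxy]-3-(2,4-dimethoxyphenyl)propanoate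
Product: 7 methyl (2R,3R)-2-(4-bromo-2-methoxyphenyl)-3-(2,4-dimethoxyphenyl)-3-hydroxypropanoate
Conditions: TBAF, AcOH, THF, 0 °C
Reagents that add atoms: none
Why: Fluoride desilylation; the acetic acid buffer keeps the medium from becoming basic, so the β-hydroxy ester neither undergoes retro-aldol cleavage nor epimerises, and both stereocentres are carried over.

Step 6
Reactants: 7 methyl (2R,3R)-2-(4-bromo-2-methoxyphenyl)-3-(2,4-dimethoxyphenyl)-3-hydroxypropanoate
Product: 8 methyl (2R,3R)-6-bromo-2-(2,4-dimethoxyphenyl)-4-methoxy-2,3-dihydro-1-benzofuran-3-carboxylate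
Conditions: Pd(OAc)2 (10 mol%), PhI(OAc)2 (1.5 equiv), Li2CO3 (1.5 equiv), C6F6, 100 °C
Reagents that add atoms: none
Why: The hydroxyl of 7 is deprotonated by Li2CO3 and binds divalent palladium, which cleaves the C6–H bond of the bromoaryl ring (the future C7a'–H) by concerted metalation–deprotonation to give a six-membered oxapalladacycle. PhI(OAc)2 oxidises this palladacycle to tetravalent palladium, and aryl–oxygen reductive elimination forms the O1'–C7a' bond and returns divalent palladium. The closest known reaction type is the hydroxyl-directed palladium-catalysed C–H activation/C–O cyclisation that converts 3-aryl-3-hydroxy-2-arylpropanoates from carbene C–H insertion into dihydrobenzofurans. The five-membered ring closes by contraction of the six-membered palladacycle in the reductive elimination, not by a nucleophilic closure, so no Baldwin constraint applies. No stereocentre is created: C2' and C3' take part in no bond change, so the syn arrangement of 7 becomes the 2',3'-trans relation of 8. Site selectivity between the two ortho positions of the bromoaryl ring is secured because one of them carries the methoxy group, and the ortho C–H bonds of ring A' would need a five-membered palladacycle and a four-membered ether and are unproductive. Chemoselectivity against oxidation of the secondary alcohol is helped by the neighbouring ester and aryl groups, which slow β-hydride loss, and by the non-polar medium with an insoluble mild base, which also disfavours retro-aldol cleavage. The C–Br bond is left alone because no zerovalent palladium builds up under the oxidising conditions.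

Step 7
Reactants: 8 methyl (2R,3R)-6-bromo-2-(2,4-dimethoxyphenyl)-4-methoxy-2,3-dihydro-1-benzofuran-3-carboxylate
Product: 9 (2R,3R)-6-bromo-2-(2,4-dimethoxyphenyl)-4-methoxy-2,3-dihydro-1-benzofuran-3-carboxylic acid
Conditions: Me3SnOH, 1,2-dichloroethane, 80 °C; then aq. HCl work-up
Reagents that add atoms: trimethyltin hydroxide, C[Sn](C)(C)O
Why: Neutral ester hydrolysis with trimethyltin hydroxide; it avoids the C3' enolate, whose β-elimination of the ring oxygen would open the furan and erase C2'. Epimerisation at C3' would in any case be harmless because that centre is remade in step 8.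

Step 8
Reactants: 9 (2R,3R)-6-bromo-2-(2,4-dimethoxyphenyl)-4-methoxy-2,3-dihydro-1-benzofuran-3-carboxylic acid; 10 1-bromo-3,5-dimethoxybenzene
Product: 13 (2R,3R)-6-bromo-3-(3,5-dimethoxyphenyl)-2-(2,4-dimethoxyphenyl)-4-methoxy-2,3-dihydro-1-benzofuran, via N-hydroxyphthalimide ester 11 (not isolated), via bis(3,5-dimethoxyphenyl)zinc 12 (not isolated)
Conditions: a) 9, NHPI, DIC, DMAP (cat.), CH2Cl2, rt; b) 10, Mg, THF, then ZnCl2 (0.5 equiv); c) Fe(acac)3 (10 mol%), dppBz (12 mol%), 12 (1.5 equiv), THF/toluene, rt
Reagents that add atoms: none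
Why: Iron-catalysed decarboxylative Negishi-type arylation of a redox-active ester: electron transfer from the low-valent aryliron species to 11 releases phthalimide anion and CO2 and leaves a planar benzylic radical at C3'. The aryl group is delivered to the face away from the C2' aryl group, which sets C3' as R (trans). The iron–bisphosphine catalyst reacts with the activated ester by electron transfer and is not expected to insert into the aryl C–Br bond.

Step 9
Reactants: 14 (4-methoxyphenyl)methanol
Product: 15 tert-butyl[(4-methoxyphenyl)methoxy]dimethylsilane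
Conditions: TBSCl, imidazole, CH2Cl2, rt
Reagents that add atoms: tert-butyldimethylsilyl chloride, CC(C)(C)[Si](C)(C)Cl
Why: Silylation of a primary alcohol, as in step 3.

Step 10
Reactants: 3 methyl 2-(4-bromo-2-methoxyphenyl)-2-diazoacetate; 15 tert-butyl[(4-methoxyphenyl)methoxy]dimethylsilane
Product: 16 methyl (2R,3R)-2-(4-bromo-2-methoxyphenyl)-3-[(tert-butyldimethylsilyl)oxy]-3-(4-methoxyphenyl)propanoate
Conditions: Rh2(S-PTAD)4 (1 mol%), 15 (2 equiv), 2,2-dimethylbutane, 50 °C, slow addition of 3
Reagents that add atoms: none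
Why: Intermolecular rhodium carbene C–H insertion as in step 4, here on a para-methoxybenzyl silyl ether without an ortho substituent, the most favourable substrate class. The same catalyst enantiomer sets C3 as R and the syn (2R) relation.

Step 11
Reactants: 16 methyl (2R,3R)-2-(4-bromo-2-methoxyphenyl)-3-[(tert-butyldimethylsilyl)oxy]-3-(4-methoxyphenyl)propanoate
Product: 17 methyl (2R,3R)-2-(4-bromo-2-methoxyphenyl)-3-hydroxy-3-(4-methoxyphenyl)propanoate
Conditions: TBAF, AcOH, THF, 0 °C
Reagents that add atoms: none
Why: Buffered fluoride desilylation as in step 5; the stereocentres are not touched.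

Step 12
Reactants: 17 methyl (2R,3R)-2-(4-bromo-2-methoxyphenyl)-3-hydroxy-3-(4-methoxyphenyl)propanoate
Product: 18 methyl (2R,3R)-6-bromo-4-methoxy-2-(4-methoxyphenyl)-2,3-dihydro-1-benzofuran-3-carboxylate
Conditions: Pd(OAc)2 (10 mol%), PhI(OAc)2 (1.5 equiv), Li2CO3 (1.5 equiv), C6F6, 100 °C
Reagents that add atoms: none
Why: Hydroxyl-directed palladium-catalysed C–H activation/C–O cyclisation as in step 6, forming O1–C7a at the only free ortho C–H. The syn alcohol gives the 2,3-trans ester with both stereocentres retained.

Step 13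
Reactants: 18 methyl (2R,3R)-6-bromo-4-methoxy-2-(4-methoxyphenyl)-2,3-dihydro-1-benzofuran-3-carboxylate
Product: 19 (2R,3R)-6-bromo-4-methoxy-2-(4-methoxyphenyl)-2,3-dihydro-1-benzofuran-3-carboxylic acid
Conditions: Me3SnOH, 1,2-dichloroethane, 80 °C; then aq. HCl work-up
Reagents that add atoms: trimethyltin hydroxide, C[Sn](C)(C)O
Why: Neutral ester hydrolysis with trimethyltin hydroxide as in step 7, so that C2 is not put at risk by enolate-driven ring opening.

Step 14
Reactants: 19 (2R,3R)-6-bromo-4-methoxy-2-(4-methoxyphenyl)-2,3-dihydro-1-benzofuran-3-carboxylic acid; 13 (2R,3R)-6-bromo-3-(3,5-dimethoxyphenyl)-2-(2,4-dimethoxyphenyl)-4-methoxy-2,3-dihydro-1-benzofuran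
Product: 22 (2R,3R)-6-bromo-3-[(2R,3R)-3-(3,5-dimethoxyphenyl)-2-(2,4-dimethoxyphenyl)-4-methoxy-2,3-dihydro-1-benzofuran-6-yl]-4-methoxy-2-(4-methoxyphenyl)-2,3-dihydro-1-benzofuran, via N-hydroxyphthalimide ester 20 (not isolated), via diarylzinc reagent 21 (not isolated)
Conditions: a) 19, NHPI, DIC, DMAP (cat.), CH2Cl2, rt; b) 13 (2.4 equiv), t-BuLi (4.8 equiv), THF, −78 °C, then ZnCl2 (1.2 equiv), MgBr2·OEt2; c) Fe(acac)3 (10 mol%), dppBz (12 mol%), THF/toluene, rt
Reagents that add atoms: none
Why: Iron-catalysed decarboxylative Negishi-type arylation as in step 8; the aryl nucleophile is again a 3,5-dioxygenated phenyl group without ortho substituents, so step 8 is a close model. The C3 radical from 20 accepts the aryl group on the face away from the 4-methoxyphenyl group, which sets C3 as R (trans). Bromine–lithium exchange on 13 at low temperature is faster than any benzylic deprotonation, and the C6–Br bond of 20 is not touched by the iron catalyst.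

Step 15
Reactants: 22 (2R,3R)-6-bromo-3-[(2R,3R)-3-(3,5-dimethoxyphenyl)-2-(2,4-dimethoxyphenyl)-4-methoxy-2,3-dihydro-1-benzofuran-6-yl]-4-methoxy-2-(4-methoxyphenyl)-2,3-dihydro-1-benzofuran; 23 1-ethenyl-4-methoxybenzene
Product: 24 (2R,3R)-3-[(2R,3R)-3-(3,5-dimethoxyphenyl)-2-(2,4-dimethoxyphenyl)-4-methoxy-2,3-dihydro-1-benzofuran-6-yl]-4-methoxy-2-(4-methoxyphenyl)-6-[(E)-2-(4-methoxyphenyl)ethenyl]-2,3-dihydro-1-benzofuran
Conditions: Pd2(dba)3 (2.5 mol%), [HP(t-Bu)3]BF4 (10 mol%), Cy2NMe, 1,4-dioxane, 80 °C
Reagents that add atoms: none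
Why: Heck reaction: oxidative addition of zerovalent palladium into C6–Br, syn insertion of the styrene with the aryl group on the terminal carbon, and syn β-hydride elimination give the E stilbene. No ester or other base-labile group remains in 22, and the four stereocentres are remote from the reacting site.

Step 16
Reactants: 24 (2R,3R)-3-[(2R,3R)-3-(3,5-dimethoxyphenyl)-2-(2,4-dimethoxyphenyl)-4-methoxy-2,3-dihydro-1-benzofuran-6-yl]-4-methoxy-2-(4-methoxyphenyl)-6-[(E)-2-(4-methoxyphenyl)ethenyl]-2,3-dihydro-1-benzofuran
Product: 25 4-[(2R,3R)-3-(3,5-dihydroxyphenyl)-4-hydroxy-6-{(2R,3R)-4-hydroxy-2-(4-hydroxyphenyl)-6-[(E)-2-(4-hydroxyphenyl)ethenyl]-2,3-dihydro-1-benzofuran-3-yl}-2,3-dihydro-1-benzofuran-2-yl]benzene-1,3-diol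
Conditions: BBr3 (excess), CH2Cl2, −78 °C to 0 °C; MeOH then water quench, degassed work-up
Reagents that add atoms: none
Why: Lewis-acid cleavage of aryl methyl ethers: each ether oxygen binds boron and bromide removes the methyl group by SN2 attack, and hydrolysis frees the phenols. Any transient opening of the C2–O1 or C2'–O1' bond should reclose to the trans ring, because C3 and C3' are not touched and trans is the more stable arrangement.

## Compound list

1 | 2-(4-bromo-2-methoxyphenyl)acetic acid | COc1cc(Br)ccc1CC(=O)O | starting material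
2 | methyl 2-(4-bromo-2-methoxyphenyl)acetate | COC(=O)Cc1ccc(Br)cc1OC | intermediate
3 | methyl 2-(4-bromo-2-methoxyphenyl)-2-diazoacetate | COC(=O)C(=[N+]=[N-])c1ccc(Br)cc1OC | intermediate
4 | (2,4-dimethoxyphenyl)methanol | COc1ccc(CO)c(OC)c1 | starting material
5 | tert-butyl[(2,4-dimethoxyphenyl)methoxy]dimethylsilane | COc1ccc(CO[Si](C)(C)C(C)(C)C)c(OC)c1 | intermediate
6 | methyl (2R,3R)-2-(4-bromo-2-methoxyphenyl)-3-[(tert-butyldimethylsilyl)oxy]-3-(2,4-dimethoxyphenyl)propanoate | CC(C)(C)[Si](C)(C)O[C@@H](c1ccc(OC)cc1OC)[C@@H](c1ccc(Br)cc1OC)C(=O)OC | intermediate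
7 | methyl (2R,3R)-2-(4-bromo-2-methoxyphenyl)-3-(2,4-dimethoxyphenyl)-3-hydroxypropanoate | O[C@@H](c1ccc(OC)cc1OC)[C@@H](c1ccc(Br)cc1OC)C(=O)OC | intermediate
8 | methyl (2R,3R)-6-bromo-2-(2,4-dimethoxyphenyl)-4-methoxy-2,3-dihydro-1-benzofuran-3-carboxylate | Brc1cc(OC)c2c(c1)O[C@@H](c1ccc(OC)cc1OC)[C@@H]2C(=O)OC | intermediate
9 | (2R,3R)-6-bromo-2-(2,4-dimethoxyphenyl)-4-methoxy-2,3-dihydro-1-benzofuran-3-carboxylic acid | Brc1cc(OC)c2c(c1)O[C@@H](c1ccc(OC)cc1OC)[C@@H]2C(=O)O | intermediate
10 | 1-bromo-3,5-dimethoxybenzene | COc1cc(Br)cc(OC)c1 | starting material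
11 | 1,3-dioxoisoindolin-2-yl (2R,3R)-6-bromo-2-(2,4-dimethoxyphenyl)-4-methoxy-2,3-dihydro-1-benzofuran-3-carboxylate | Brc1cc(OC)c2c(c1)O[C@@H](c1ccc(OC)cc1OC)[C@@H]2C(=O)ON1C(=O)c2ccccc2C1=O | intermediate
12 | bis(3,5-dimethoxyphenyl)zinc | COc1cc(OC)cc([Zn]c2cc(OC)cc(OC)c2)c1 | intermediate
13 | (2R,3R)-6-bromo-3-(3,5-dimethoxyphenyl)-2-(2,4-dimethoxyphenyl)-4-methoxy-2,3-dihydro-1-benzofuran | Brc1cc(OC)c2c(c1)O[C@@H](c1ccc(OC)cc1OC)[C@@H]2c1cc(OC)cc(OC)c1 | intermediate
14 | (4-methoxyphenyl)methanol | COc1ccc(CO)cc1 | starting material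
15 | tert-butyl[(4-methoxyphenyl)methoxy]dimethylsilane | COc1ccc(CO[Si](C)(C)C(C)(C)C)cc1 | intermediate
16 | methyl (2R,3R)-2-(4-bromo-2-methoxyphenyl)-3-[(tert-butyldimethylsilyl)oxy]-3-(4-methoxyphenyl)propanoate | CC(C)(C)[Si](C)(C)O[C@@H](c1ccc(OC)cc1)[C@@H](c1ccc(Br)cc1OC)C(=O)OC | intermediate
17 | methyl (2R,3R)-2-(4-bromo-2-methoxyphenyl)-3-hydroxy-3-(4-methoxyphenyl)propanoate | O[C@@H](c1ccc(OC)cc1)[C@@H](c1ccc(Br)cc1OC)C(=O)OC | intermediate
18 | methyl (2R,3R)-6-bromo-4-methoxy-2-(4-methoxyphenyl)-2,3-dihydro-1-benzofuran-3-carboxylate | Brc1cc(OC)c2c(c1)O[C@@H](c1ccc(OC)cc1)[C@@H]2C(=O)OC | intermediate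
19 | (2R,3R)-6-bromo-4-methoxy-2-(4-methoxyphenyl)-2,3-dihydro-1-benzofuran-3-carboxylic acid | Brc1cc(OC)c2c(c1)O[C@@H](c1ccc(OC)cc1)[C@@H]2C(=O)O | intermediate
20 | 1,3-dioxoisoindolin-2-yl (2R,3R)-6-bromo-4-methoxy-2-(4-methoxyphenyl)-2,3-dihydro-1-benzofuran-3-carboxylate | Brc1cc(OC)c2c(c1)O[C@@H](c1ccc(OC)cc1)[C@@H]2C(=O)ON1C(=O)c2ccccc2C1=O | intermediate
21 | bis[(2R,3R)-3-(3,5-dimethoxyphenyl)-2-(2,4-dimethoxyphenyl)-4-methoxy-2,3-dihydro-1-benzofuran-6-yl]zinc | [Zn](c1cc(OC)c2c(c1)O[C@@H](c1ccc(OC)cc1OC)[C@@H]2c1cc(OC)cc(OC)c1)c1cc(OC)c2c(c1)O[C@@H](c1ccc(OC)cc1OC)[C@@H]2c1cc(OC)cc(OC)c1 | intermediate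
22 | (2R,3R)-6-bromo-3-[(2R,3R)-3-(3,5-dimethoxyphenyl)-2-(2,4-dimethoxyphenyl)-4-methoxy-2,3-dihydro-1-benzofuran-6-yl]-4-methoxy-2-(4-methoxyphenyl)-2,3-dihydro-1-benzofuran | Brc1cc(OC)c2c(c1)O[C@@H](c1ccc(OC)cc1)[C@@H]2c1cc(OC)c2c(c1)O[C@@H](c1ccc(OC)cc1OC)[C@@H]2c1cc(OC)cc(OC)c1 | intermediate
23 | 1-ethenyl-4-methoxybenzene | COc1ccc(C=C)cc1 | starting material
24 | (2R,3R)-3-[(2R,3R)-3-(3,5-dimethoxyphenyl)-2-(2,4-dimethoxyphenyl)-4-methoxy-2,3-dihydro-1-benzofuran-6-yl]-4-methoxy-2-(4-methoxyphenyl)-6-[(E)-2-(4-methoxyphenyl)ethenyl]-2,3-dihydro-1-benzofuran | COc1ccc(/C=C/c2cc(OC)c3c(c2)O[C@@H](c2ccc(OC)cc2)[C@@H]3c2cc(OC)c3c(c2)O[C@@H](c2ccc(OC)cc2OC)[C@@H]3c2cc(OC)cc(OC)c2)cc1 | intermediate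
25 | 4-[(2R,3R)-3-(3,5-dihydroxyphenyl)-4-hydroxy-6-{(2R,3R)-4-hydroxy-2-(4-hydroxyphenyl)-6-[(E)-2-(4-hydroxyphenyl)ethenyl]-2,3-dihydro-1-benzofuran-3-yl}-2,3-dihydro-1-benzofuran-2-yl]benzene-1,3-diol | Oc1ccc(/C=C/c2cc(O)c3c(c2)O[C@@H](c2ccc(O)cc2)[C@@H]3c2cc(O)c3c(c2)O[C@@H](c2ccc(O)cc2O)[C@@H]3c2cc(O)cc(O)c2)cc1 | target

## Step count and least certain steps

Total: 16 steps. Longest linear sequence: 10 steps (steps 1, 2, 4, 5, 6, 7, 8, 14, 15, 16).

**Step 6 (key step; the same concerns apply in milder form to step 12).** The most likely failures are oxidation of the secondary benzylic alcohol through β-hydride loss from the palladium alkoxide, retro-aldol fragmentation of that alkoxide at 100 °C, and oxidative attack of the hypervalent iodine reagent on the very electron-rich ring A'. All three compete with a cyclometalation that has to occur next to a substituted benzylic carbon. The fallback sets out from 1 and comes back to the route at 8; it makes the same O1'–C7a' bond by cross-coupling to a halide installed before any oxidisable alcohol exists. Carboxylate-directed ortho C–H iodination of 1 (Pd(OAc)2, PhI(OAc)2, I2, DMF) at its only free ortho position should give 2-(4-bromo-2-iodo-6-methoxyphenyl)acetic acid F1. Its pivaloyl mixed anhydride acylates lithiated (4R)-4-benzyl-1,3-oxazolidin-2-one to give the N-acyl oxazolidinone F2. An Evans syn-aldol reaction (Bu2BOTf, i-Pr2NEt, then 2,4-dimethoxybenzaldehyde) should give the (2R,3R) aldol adduct F3, and methanolysis with MeOMgBr gives the iodo hydroxy ester F4. A copper-catalysed intramolecular Ullmann-type etherification (CuI, 1,10-phenanthroline, Cs2CO3, toluene), selective for C–I over C–Br, then closes the ring to 8.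

**Step 4 (less so step 10).** The carbene may insert into its own ortho methoxy group, attack the electron-rich arene of 5 as an electrophile, or simply dimerise, because both partners carry ortho substituents that slow the intermolecular insertion. Erosion of the syn and enantiofacial selectivity is the second concern. The fallback sets out from 1 and comes back at 7. Acid 1 is converted through its pivaloyl mixed anhydride into (4R)-4-benzyl-3-[2-(4-bromo-2-methoxyphenyl)acetyl]-1,3-oxazolidin-2-one F5. An Evans syn-aldol reaction of its boron enolate with 2,4-dimethoxybenzaldehyde should give the (2R,3R) adduct F6, and methanolysis with MeOMgBr at 0 °C gives 7 and returns the auxiliary.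

**Step 14.** The aryl bromide of the ester partner may be drawn into the coupling. Transfer of the large aryl group from zinc to iron may be slow, so that the benzylic radical dimerises or is reduced. The reagent economy is poor, because only one aryl group of 21 is delivered and an excess is needed. The fallback sets out from 18 and 13 and comes back at 24; it installs the alkene first, so the ester partner is halide-free and a nickel catalyst with a monoaryl zinc reagent can be used. A Heck reaction of 18 with 23 (Pd2(dba)3, [HP(t-Bu)3]BF4, Cy2NMe, rt to 50 °C) gives the stilbene ester F7, and Me3SnOH hydrolysis gives the stilbene acid F8, which is activated as its N-hydroxyphthalimide ester F9. Bromide 13 is converted by t-BuLi and ZnCl2 into the arylzinc chloride F10. Nickel-catalysed decarboxylative Negishi coupling of F9 with F10 (NiCl2(dme), 4,4'-di-tert-butyl-2,2'-bipyridine, THF/DMF, rt) then gives 24 directly.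

**Step 16.** Ionisation of the benzylic C2'–O1' bond may be followed by elimination instead of reclosure. Acid-promoted addition or oligomerisation at the electron-rich stilbene is possible, and cleavage of all eight ethers may be incomplete. The fallback sets out from 22 and comes back at 25; it moves the ether cleavage in front of the alkene-forming step and finishes under mild base. BBr3 demethylation of 22, which has no alkene, gives the heptaphenol bromide F11, and acetylation (Ac2O, pyridine) gives the heptaacetate F12. A Heck reaction with 4-ethenylphenyl acetate (Pd(OAc)2, P(o-tol)3, Et3N, DMF, 90 °C) gives the octaacetate F13, and methanolysis (K2CO3, MeOH, 0 °C, degassed) gives 25.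

## Further compounds

F1 | step 6 | 2-(4-bromo-2-iodo-6-methoxyphenyl)acetic acid | COc1cc(Br)cc(I)c1CC(=O)O
F2 | step 6 | (4R)-4-benzyl-3-[2-(4-bromo-2-iodo-6-methoxyphenyl)acetyl]-1,3-oxazolidin-2-one | COc1cc(Br)cc(I)c1CC(=O)N1[C@H](Cc2ccccc2)COC1=O
F3 | step 6 | (4R)-4-benzyl-3-[(2R,3R)-2-(4-bromo-2-iodo-6-methoxyphenyl)-3-(2,4-dimethoxyphenyl)-3-hydroxypropanoyl]-1,3-oxazolidin-2-one | O[C@@H](c1ccc(OC)cc1OC)[C@@H](c1c(I)cc(Br)cc1OC)C(=O)N1[C@H](Cc2ccccc2)COC1=O
F4 | step 6 | methyl (2R,3R)-2-(4-bromo-2-iodo-6-methoxyphenyl)-3-(2,4-dimethoxyphenyl)-3-hydroxypropanoate | O[C@@H](c1ccc(OC)cc1OC)[C@@H](c1c(I)cc(Br)cc1OC)C(=O)OC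
F5 | step 4 | (4R)-4-benzyl-3-[2-(4-bromo-2-methoxyphenyl)acetyl]-1,3-oxazolidin-2-one | COc1cc(Br)ccc1CC(=O)N1[C@H](Cc2ccccc2)COC1=O
F6 | step 4 | (4R)-4-benzyl-3-[(2R,3R)-2-(4-bromo-2-methoxyphenyl)-3-(2,4-dimethoxyphenyl)-3-hydroxypropanoyl]-1,3-oxazolidin-2-one | O[C@@H](c1ccc(OC)cc1OC)[C@@H](c1ccc(Br)cc1OC)C(=O)N1[C@H](Cc2ccccc2)COC1=O
F7 | step 14 | methyl (2R,3R)-4-methoxy-2-(4-methoxyphenyl)-6-[(E)-2-(4-methoxyphenyl)ethenyl]-2,3-dihydro-1-benzofuran-3-carboxylate | COc1ccc(/C=C/c2cc(OC)c3c(c2)O[C@@H](c2ccc(OC)cc2)[C@@H]3C(=O)OC)cc1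
F8 | step 14 | (2R,3R)-4-methoxy-2-(4-methoxyphenyl)-6-[(E)-2-(4-methoxyphenyl)ethenyl]-2,3-dihydro-1-benzofuran-3-carboxylic acid | COc1ccc(/C=C/c2cc(OC)c3c(c2)O[C@@H](c2ccc(OC)cc2)[C@@H]3C(=O)O)cc1
F9 | step 14 | 1,3-dioxoisoindolin-2-yl (2R,3R)-4-methoxy-2-(4-methoxyphenyl)-6-[(E)-2-(4-methoxyphenyl)ethenyl]-2,3-dihydro-1-benzofuran-3-carboxylate | COc1ccc(/C=C/c2cc(OC)c3c(c2)O[C@@H](c2ccc(OC)cc2)[C@@H]3C(=O)ON2C(=O)c4ccccc4C2=O)cc1
F10 | step 14 | chlorido[(2R,3R)-3-(3,5-dimethoxyphenyl)-2-(2,4-dimethoxyphenyl)-4-methoxy-2,3-dihydro-1-benzofuran-6-yl]zinc | Cl[Zn]c1cc(OC)c2c(c1)O[C@@H](c1ccc(OC)cc1OC)[C@@H]2c1cc(OC)cc(OC)c1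
F11 | step 16 | 4-[(2R,3R)-6-[(2R,3R)-6-bromo-4-hydroxy-2-(4-hydroxyphenyl)-2,3-dihydro-1-benzofuran-3-yl]-3-(3,5-dihydroxyphenyl)-4-hydroxy-2,3-dihydro-1-benzofuran-2-yl]benzene-1,3-diol | Brc1cc(O)c2c(c1)O[C@@H](c1ccc(O)cc1)[C@@H]2c1cc(O)c2c(c1)O[C@@H](c1ccc(O)cc1O)[C@@H]2c1cc(O)cc(O)c1
F12 | step 16 | heptaacetate of F11 (all seven phenols as acetates) | Brc1cc(OC(C)=O)c2c(c1)O[C@@H](c1ccc(OC(C)=O)cc1)[C@@H]2c1cc(OC(C)=O)c2c(c1)O[C@@H](c1ccc(OC(C)=O)cc1OC(C)=O)[C@@H]2c1cc(OC(C)=O)cc(OC(C)=O)c1
F13 | step 16 | octaacetate of 25 (all eight phenols as acetates) | CC(=O)Oc1ccc(/C=C/c2cc(OC(C)=O)c3c(c2)O[C@@H](c2ccc(OC(C)=O)cc2)[C@@H]3c2cc(OC(C)=O)c3c(c2)O[C@@H](c2ccc(OC(C)=O)cc2OC(C)=O)[C@@H]3c2cc(OC(C)=O)cc(OC(C)=O)c2)cc1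
A1 | alternative 1 | 6-chloro-4-methoxy-1-benzofuran | COc1cc(Cl)cc2occc12
A2 | alternative 1 | 2-(2,4-dimethoxyphenyl)-4,4,5,5-tetramethyl-1,3,2-dioxaborolane | COc1ccc(B2OC(C)(C)C(C)(C)O2)c(OC)c1
A3 | alternative 1 | 3,5-dimethoxyphenyl trifluoromethanesulfonate | COc1cc(OC)cc(OS(=O)(=O)C(F)(F)F)c1
A4 | alternative 1 | 2-[(2R,3R)-6-chloro-3-(3,5-dimethoxyphenyl)-2-(2,4-dimethoxyphenyl)-4-methoxy-2,3-dihydro-1-benzofuran-2-yl]-4,4,5,5-tetramethyl-1,3,2-dioxaborolane | Clc1cc(OC)c2c(c1)O[C@@](B1OC(C)(C)C(C)(C)O1)(c1ccc(OC)cc1OC)[C@@H]2c1cc(OC)cc(OC)c1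
A5 | alternative 2 | (3E)-4-[(2R,3R)-4-methoxy-2-(4-methoxyphenyl)-6-[(E)-2-(4-methoxyphenyl)ethenyl]-2,3-dihydro-1-benzofuran-3-yl]but-3-en-2-one | COc1ccc(/C=C/c2cc(OC)c3c(c2)O[C@@H](c2ccc(OC)cc2)[C@@H]3/C=C/C(C)=O)cc1
A6 | alternative 2 | dimethyl propanedioate | COC(=O)CC(=O)OC
A7 | alternative 2 | methyl 6-[(2R,3R)-4-methoxy-2-(4-methoxyphenyl)-6-[(E)-2-(4-methoxyphenyl)ethenyl]-2,3-dihydro-1-benzofuran-3-yl]-2,4-dioxocyclohexane-1-carboxylate | COc1ccc(/C=C/c2cc(OC)c3c(c2)O[C@@H](c2ccc(OC)cc2)[C@@H]3C2CC(=O)CC(=O)C2C(=O)OC)cc1
A8 | alternative 3 | bis-hydrazone of [4-bromo-2-methoxy-6-[(4-methoxyphenyl)methoxy]phenyl]{4-(3,5-dimethoxybenzoyl)-3-[(2,4-dimethoxyphenyl)methoxy]-5-methoxyphenyl}methanone | NN=C(c1c(OC)cc(Br)cc1OCc1ccc(OC)cc1)c1cc(OC)c(C(=NN)c2cc(OC)cc(OC)c2)c(OCc2ccc(OC)cc2OC)c1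
A9 | alternative 3 | (2S,3R)-6-bromo-3-[(2S,3R)-3-(3,5-dimethoxyphenyl)-2-(2,4-dimethoxyphenyl)-4-methoxy-2,3-dihydro-1-benzofuran-6-yl]-4-methoxy-2-(4-methoxyphenyl)-2,3-dihydro-1-benzofuran | Brc1cc(OC)c2c(c1)O[C@H](c1ccc(OC)cc1)[C@@H]2c1cc(OC)c2c(c1)O[C@H](c1ccc(OC)cc1OC)[C@@H]2c1cc(OC)cc(OC)c1
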